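**Retrosynthetic overview**

1. Feature: in ring A (C1 OMe, C2 Br, C3 H, C4 Br, C5 H, C6 O–ring B) the brominated C2 sits beside the oxygen-bearing C1, which is the pattern left when a CBr2 unit is inserted next to an enol-ether carbon.
2. C1–OMe comes from the phenol by O-methylation; C4–Br comes from bromination para to OH; the aromatic ring A comes from 2-bromo-6-aryloxycyclohex-2-enone by bromination and dehydrobromination.
3. Key disconnection: C1–C2 and C2–C3 of ring A, leading back to dibromocarbene plus the five-membered silyl enol ether (one-carbon ring enlargement, 5 to 6).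
4. The silyl enol ether comes from 2-(2,4-dibromophenoxy)cyclopentanone, made from 2-chlorocyclopentanone and 2,4-dibromophenol (C6–O bond by SN2).
5. Ring order: ring B and the cyclopentanone ring are bought; ring A is made by ring enlargement and aromatized afterwards.

Key step: step 3

Remark on the chemistry: the target is achiral, so 1, 3, 4, 6, 7 and 8 are handled as racemates and no stereocontrol is needed.

**Route**

Step 1
Reactants: 1 2-chlorocyclopentan-1-one (racemic); 2 2,4-dibromophenol
Product: 3 2-(2,4-dibromophenoxy)cyclopentan-1-one (racemic)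
Conditions: K2CO3, KI (cat.), acetone, reflux
Reagents that add atoms: none
Why: Williamson-type SN2 substitution of the carbonyl-activated secondary chloride by the weakly basic 2,4-dibromophenoxide (KI assists by Finkelstein exchange), which is too poor a base to start a Favorskii rearrangement; the new C2 stereocenter is racemic and is erased later.

Step 2
Reactants: 3 2-(2,4-dibromophenoxy)cyclopentan-1-one
Product: 4 5-(2,4-dibromophenoxy)-1-(trimethylsilyloxy)cyclopent-1-ene (racemic)
Conditions: LiN(SiMe3)2, Me3SiCl, THF, −78 °C (3 added last); Et3N, pentane, filtration, used crude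
Reagents that add atoms: chlorotrimethylsilane, C[Si](C)(C)Cl
Why: Kinetic enolization with the bulky amide should take a proton from the open C5 methylene and not the tertiary, aryloxy-shielded C2–H, as is usual for α-alkoxy ketones, and O-silylation by the Me3SiCl already present (internal quench) traps the lithium enolate before it can equilibrate; LiN(SiMe3)2 is too weak a base to metalate the dibromoarene.

Step 3
Reactants: 4 5-(2,4-dibromophenoxy)-1-(trimethylsilyloxy)cyclopent-1-ene; 5 bromoform
Product: 7 2-bromo-6-(2,4-dibromophenoxy)cyclohex-2-en-1-one (racemic), via silyloxy dibromocyclopropane 6 (not isolated)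
Conditions: CHBr3 (added slowly), KOtBu, pentane, −20 °C to rt; filtration; then toluene, 60 °C
Reagents that add atoms: none
Why: Deprotonation of bromoform by KOtBu and α-elimination of bromide give singlet dibromocarbene, which adds as an electrophile in a concerted [2+1] cheletropic step to the electron-rich C1=C2 enol ether bond of 4 and so forms both new C–C bonds of cyclopropane 6 (the three-membered ring closes by cycloaddition, probably anti to the aryloxy group, which is of no consequence). In 6 the endo bromide ionizes with help from the silyloxy oxygen while the ring-fusion bond (the former C1–C2 bond of 4) breaks in a disrotatory two-electron electrocyclic opening (Woodward–Hoffmann–DePuy rule), so ring A is not closed by a cyclization but arises by merging the three- and five-membered rings into a six-membered 2-bromo-1-silyloxyallyl cation, which gives up its silyl group to bromide and leaves enone 7. The closest known reaction type is the dihalocarbene ring expansion of cyclic trimethylsilyl enol ethers to 2-halocycloalk-2-enones. No lasting stereocenter is made: C6 of 7 is inherited racemic from 4 and vanishes on aromatization. The step needs chemoselectivity for the enol ether over the arenes and over Si–O cleavage by alkoxide, which the nucleophilic enol ether, the electron-poor dibromophenyl ring and the use of solid KOtBu in pentane at low temperature should secure; the place of the inserted carbon (ring A C2, between carbonyl C1 and C3, remote from the aryloxy carbon C6) is fixed by the position of the double bond in 4.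

Step 4
Reactants: 7 2-bromo-6-(2,4-dibromophenoxy)cyclohex-2-en-1-one
Product: 10 2,4-dibromo-6-(2,4-dibromophenoxy)phenol, via 6-bromo ketone 8 (not isolated), via monobromophenol 9 (not isolated)
Conditions: Br2 (2.1 equiv), dry AcOH, rt then 60 °C
Reagents that add atoms: bromine, BrBr
Why: Acid-catalysed α-bromination of the ketone at C6 (its only α-hydrogen), dehydrobromination toward C5 driven by aromatization with tautomerization to phenol 9, and electrophilic aromatic bromination of 9 at C4, the only free position activated by the hydroxyl (both ortho positions are occupied and ring B is deactivated by two bromines), should follow one another in one flask; the racemic C6 centre disappears.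

Step 5
Reactants: 10 2,4-dibromo-6-(2,4-dibromophenoxy)phenol
Product: 11 1,5-dibromo-3-(2,4-dibromophenoxy)-2-methoxybenzene (2,4-dibromo-6-(2,4-dibromophenoxy)anisole, the target)
Conditions: MeI, K2CO3, acetone, reflux
Reagents that add atoms: iodomethane, CI
Why: Williamson O-methylation (SN2) of the acidic, doubly ortho-substituted phenoxide with the small electrophile iodomethane, with no other nucleophilic site in the molecule.

**Compound list**

1 | 2-chlorocyclopentan-1-one (racemic) | O=C1CCCC1Cl | starting material
2 | 2,4-dibromophenol | Oc1ccc(Br)cc1Br | starting material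
3 | 2-(2,4-dibromophenoxy)cyclopentan-1-one (racemic) | O=C1CCCC1Oc1ccc(Br)cc1Br | intermediate
4 | 5-(2,4-dibromophenoxy)-1-(trimethylsilyloxy)cyclopent-1-ene (racemic) | C[Si](C)(C)OC1=CCCC1Oc1ccc(Br)cc1Br | intermediate
5 | bromoform | BrC(Br)Br | starting material
6 | 6,6-dibromo-2-(2,4-dibromophenoxy)-1-(trimethylsilyloxy)bicyclo[3.1.0]hexane (racemic, diastereomers not assigned, not isolated) | C[Si](C)(C)OC12C(Br)(Br)C1CCC2Oc1ccc(Br)cc1Br | intermediate
7 | 2-bromo-6-(2,4-dibromophenoxy)cyclohex-2-en-1-one (racemic) | O=C1C(Br)=CCCC1Oc1ccc(Br)cc1Br | intermediate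
8 | 2,6-dibromo-6-(2,4-dibromophenoxy)cyclohex-2-en-1-one (racemic, not isolated) | O=C1C(Br)=CCCC1(Br)Oc1ccc(Br)cc1Br | intermediate
9 | 2-bromo-6-(2,4-dibromophenoxy)phenol (not isolated) | Oc1c(Br)cccc1Oc1ccc(Br)cc1Br | intermediate
10 | 2,4-dibromo-6-(2,4-dibromophenoxy)phenol | Oc1c(Br)cc(Br)cc1Oc1ccc(Br)cc1Br | intermediate
11 | 1,5-dibromo-3-(2,4-dibromophenoxy)-2-methoxybenzene | COc1c(Br)cc(Br)cc1Oc1ccc(Br)cc1Br | target

**Step count**

Total steps: 5. Longest linear sequence: 5.

**Steps most likely to fail**

Step 3. tert-Butoxide may cleave the Si–O bond of 4 before the carbene adds, which would return ketone 3, or the base may degrade the enone as it forms. The fallback sets out from 4, comes back at 7, and separates ring enlargement from bromination. A Simmons–Smith cyclopropanation in the Furukawa form (Et2Zn, CH2I2, CH2Cl2, 0 °C) should give 2-(2,4-dibromophenoxy)-1-(trimethylsilyloxy)bicyclo[3.1.0]hexane F1. Oxidative opening with FeCl3 in DMF (Ito–Saegusa ring enlargement: alkoxy radical, β-scission of the ring-fusion bond, chlorine transfer) should give 3-chloro-6-(2,4-dibromophenoxy)cyclohexan-1-one F2. NaOAc in hot MeOH should then eliminate HCl to 6-(2,4-dibromophenoxy)cyclohex-2-en-1-one F3. Addition of Br2 to the enone double bond (CH2Cl2, 0 °C) should give 2,3-dibromo-6-(2,4-dibromophenoxy)cyclohexan-1-one F4, from which Et3N removes HBr to give 7.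

Step 2. Proton removal may occur on the aryloxy-bearing side, or the enolate may equilibrate. Either would give the regioisomeric enol ether and put the inserted carbon between C1 and C6. The fallback fixes the double bond by construction. It sets out from 2 and commercial cyclopentane-1,2-dione (O=C1CCCC1=O, present as its enol) and comes back at 7.
- Silylation (tert-butyldimethylsilyl chloride, imidazole, DMF) should give 2-(tert-butyldimethylsilyloxy)cyclopent-2-en-1-one F5.
- Luche 1,2-reduction (NaBH4, CeCl3·7H2O, MeOH, −40 °C) should give 2-(tert-butyldimethylsilyloxy)cyclopent-2-en-1-ol F6.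
- Mitsunobu etherification with 2 (PPh3, diisopropyl azodicarboxylate, THF, 0 °C) should give 1-(tert-butyldimethylsilyloxy)-5-(2,4-dibromophenoxy)cyclopent-1-ene F7. SN2 and SN2' attack lead to the same constitution.
- F7 then takes the place of 4 under the conditions of step 3. It should pass through 6,6-dibromo-1-(tert-butyldimethylsilyloxy)-2-(2,4-dibromophenoxy)bicyclo[3.1.0]hexane F8 and open to 7.

Step 4. Solvolysis of the α-bromo-α-aryloxy ketone may compete with dehydrobromination and release the aryloxy group as the phenol, or the arenes may be over-brominated. The fallback sets out from 7, comes back at 10, and takes bromine out of the dehydrogenation.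
- The kinetic α'-enolate (LiN(SiMe3)2, THF, −78 °C) is trapped with PhSeCl to give 2-bromo-6-(2,4-dibromophenoxy)-6-(phenylselanyl)cyclohex-2-en-1-one F9.
- Oxidation (H2O2, pyridine, CH2Cl2, 0 °C) should give 2-bromo-6-(2,4-dibromophenoxy)-6-(phenylseleninyl)cyclohex-2-en-1-one F10.
- Syn-elimination of F10 toward C5 and tautomerization should give phenol 9, isolated this time.
- One equivalent of Br2 (CH2Cl2, 0 °C) should then brominate C4 to give 10.

**Further compounds**

F1 | step 3 | 2-(2,4-dibromophenoxy)-1-(trimethylsilyloxy)bicyclo[3.1.0]hexane | C[Si](C)(C)OC12CC1CCC2Oc1ccc(Br)cc1Br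
F2 | step 3 | 3-chloro-6-(2,4-dibromophenoxy)cyclohexan-1-one | O=C1CC(Cl)CCC1Oc1ccc(Br)cc1Br
F3 | step 3 | 6-(2,4-dibromophenoxy)cyclohex-2-en-1-one | O=C1C=CCCC1Oc1ccc(Br)cc1Br
F4 | step 3 | 2,3-dibromo-6-(2,4-dibromophenoxy)cyclohexan-1-one | O=C1C(Br)C(Br)CCC1Oc1ccc(Br)cc1Br
F5 | step 2 | 2-(tert-butyldimethylsilyloxy)cyclopent-2-en-1-one | O=C1CCC=C1O[Si](C)(C)C(C)(C)C
F6 | step 2 | 2-(tert-butyldimethylsilyloxy)cyclopent-2-en-1-ol | OC1CCC=C1O[Si](C)(C)C(C)(C)C
F7 | step 2 | 1-(tert-butyldimethylsilyloxy)-5-(2,4-dibromophenoxy)cyclopent-1-ene | CC(C)(C)[Si](C)(C)OC1=CCCC1Oc1ccc(Br)cc1Br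
F8 | step 2 | 6,6-dibromo-1-(tert-butyldimethylsilyloxy)-2-(2,4-dibromophenoxy)bicyclo[3.1.0]hexane | CC(C)(C)[Si](C)(C)OC12C(Br)(Br)C1CCC2Oc1ccc(Br)cc1Br
F9 | step 4 | 2-bromo-6-(2,4-dibromophenoxy)-6-(phenylselanyl)cyclohex-2-en-1-one | O=C1C(Br)=CCCC1([Se]c1ccccc1)Oc1ccc(Br)cc1Br
F10 | step 4 | 2-bromo-6-(2,4-dibromophenoxy)-6-(phenylseleninyl)cyclohex-2-en-1-one | O=C1C(Br)=CCCC1([Se](=O)c1ccccc1)Oc1ccc(Br)cc1Br
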